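## Structural features

The target (23) is a daucane sesquiterpene triester: a cyclopentane (C1–C5) and a cyclohept-8-ene (C1, C5–C10) share the C1–C5 bond in a trans-fused bicyclo[5.3.0]decane. C1 is the quaternary fusion carbon with a β-methyl group, C5 carries the α-hydrogen, C8 the vinylic methyl group and C4 the isopropyl group. These locants are kept for every compound below, also for the decalin intermediates, in which ring A is C1–C6 and ring B is C1, C6–C10; β is the face of the C1 methyl group. There are six stereocentres, (1R,2S,4R,5S,6S,10S): C10, C1, C5 and C6 are contiguous, C4 and C2 complete the five-membered ring, and the quaternary C1 is flanked by two oxygenated methines (C2, C10) and by C5. Oxygen sits on alternate carbons along C10–C1–C2–C3–C4–C5–C6: the 10β-benzoate, the 2α-acetate, a free tertiary 4β-alcohol geminal to the α-isopropyl group, and the 6α-angelate; the C4–OH/C6–O pair is an aldol relationship across C5. Fragile points are the angelate (Z to E isomerisation, conjugate addition), the allylic benzoate (ionisation), the tertiary alcohol (retro-aldol cleavage or dehydration whenever C6 is a ketone under basic conditions), and the need to place three different acyl groups in a fixed order. The real difficulty is the trans fusion bond C1–C5 between a quaternary carbon and a methine inside a seven-membered ring, embedded in four contiguous stereocentres. The key step exploits the oxygen on C6 next to C5: with C6 as a carbinol carbon and C5 as a sulfonate-bearing carbon of a decalin, the quaternary C1 can be shifted from C6 to C5. This makes the C1–C5 bond, the five-membered ring and the seven-membered ring at once, and the decalin ring A that results has CH3 (C1) and isopropyl (C4) para to each other with oxygen on C2 and C5, the pattern of a p-menthane quinone.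

## Logic of the disconnections

23 ⇒ 20 + 21. Cut: the ester C–O bond at C6. The angelate is the most labile group and is put on last, so that all earlier steps meet only acetate and benzoate. Demand: acylation of the secondary C6 hydroxyl beside the free tertiary C4 hydroxyl without isomerising the (Z)-enoate.

20 ⇒ 19. Cut: the C6–H bond (carbinol back to ketone). The C4–OH/C6–OH pair is a 1,3-anti diol, the retron of a hydroxyl-directed reduction of a β-hydroxy ketone. Gain: the C6 stereocentre is derived from C4. Demand: intramolecular hydride delivery under conditions that do not trigger retro-aldol cleavage.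

19 ⇒ 17 (key). Cut: C1–C5; reconnect: C1–C6. In one sentence: a pinacol-type 1,2-shift of the quaternary carbon C1 from the carbinol carbon C6 to the sulfonate-bearing C5 of the cis-decalin 17 contracts ring A to the cyclopentane and enlarges ring B to the cycloheptenone. The C6 oxygen, C5 and the quaternary C1 of the target are exactly the migration origin, terminus and migrating group. Gain: the hydroazulene with its trans fusion is replaced by a decalin whose ring A carries CH3 and isopropyl para and oxygen on C2, C4 and C5. Demand: an equatorial C5–O bond anti-periplanar to C6–C1, which means C4–OH, C5–OMs and C6–OH all cis to each other and to the C1 methyl group, and migration of C1 in preference to C3.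

17 ⇒ 14 (through 16). Cut: C5–O and C6–O back to the C5=C6 alkene, and the S–O bond. A cis-diol syn to the adjacent C4 hydroxyl is the retron of a hydroxyl-directed osmylation. Gain: three contiguous stereocentres are traced back to C4 alone. Demand: syn face selectivity, chemoselectivity over C8=C9, and sulfonylation of the only secondary hydroxyl.

14 ⇒ 10 (through 13, 12, 11). Cut: the benzoate C–O bond and the C10–H bond (redox inversion). The cycloaddition that builds ring B gives the 10α epimer, while the target needs 10β, cis to the C1 methyl group. Gain: the C10 configuration becomes controlled by the angular methyl group. Demand: hydride attack anti to that methyl group.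

10 ⇒ 6 (through 9, 8, 7). Cut: the acetate, the C2–H bond, the C5–H bond (back to the enol triflate) and the C3–H bond (back to the epoxide C3–O bond). These changes turn the ene-dione of a quinone adduct into the 2α-oxygen, the 4β-hydroxyl and the C5=C6 alkene. Gain: C2 is derived from C4; the C5 oxygen is removed so that it can return cis to the C6 oxygen. Demand: reductive epoxide opening only at C3–O and a chemoselective triflate reduction.

6 ⇒ 4 (through 5). Cut: the two epoxide C–O bonds and the enol O–S bond. Gain: back to a plain cis-fused ene-dione. Demand: epoxidation from the convex β face (sets C4–O) and enolisation only towards C6.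

4 ⇒ 2 + 3. Cut: C1–C10 and C6–C7 (ring B), the Diels–Alder retron of the C8=C9 cyclohexene. Gain: a ten-carbon and a five-carbon unit give all fifteen skeletal carbons in one step. Demand: reaction at the methyl-substituted and not the isopropyl-substituted double bond, C10 bonded to C1, and enantiofacial control (absolute configuration of C1).

2 ⇒ 1. Cut: the O–Si bond; the dienol ether comes from the enal by γ-deprotonation.

## Other disconnections considered

Alternative 1: the first idea is to cut the C8=C9 double bond. The forward key step is a ring-closing metathesis of diene A1 (a cyclopentane with the C10 vinyl carbinol on C1 and the C6 methallyl carbinol on C5) with the second-generation Grubbs catalyst. The chosen plan is preferred because the metathesis settles no stereocentre. A1 must already contain the quaternary C1 flanked by C2, C5 and C10, the trans C1/C5 relationship and both carbinol centres, which would come from additions to neopentyl aldehydes with no built-in control. More steps would be spent on A1 than on 17.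

Alternative 2: cut C7–C8 and C9–C10. The forward key step is a de Mayo sequence: [2+2] photocycloaddition of allene to the enol acetate A2 of a cis-bicyclo[3.3.0]octane-2,4-dione, then retro-aldol opening of the strained cyclobutane to the 8-methylene-6,10-dione A3. The strain-release idea is attractive, but A3 has two undifferentiated ketones, an exocyclic alkene that must be moved selectively towards C9, and a cis ring fusion that needs epimerisation at C5 next to the retro-aldol-prone C4 carbinol. None of C5, C6 and C10 is set, and A2 needs a long synthesis of its own.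

Alternative 3: cut C4–C5. The forward key step is an intramolecular aldol addition of diketone A4 (C6 enolate onto the C4 isopropyl ketone) under equilibrating conditions, which would give 19 directly in a stereoconvergent way. The chosen plan is preferred because enolisation of A4 should favour the allylic C7 over C5, the thermodynamic outcome at C4 and C5 (cis or trans fusion, dehydration) is not secured, and A4 still contains the seven-membered ring, the quaternary C1 and an acyclic C2 carbinol. The 1,2-shift fixes C5 by inversion.

Key step: step 15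

Assumption: the (S)-BINOL–titanium catalyst of step 2 is taken to give the enantiomer 4 as drawn; if the sense of induction is the opposite, (R)-BINOL is used with no other change.

Abbreviations: TBS = tert-butyldimethylsilyl, TMEDA = N,N,N',N'-tetramethylethylenediamine, DMP = Dess–Martin periodinane.

## Route

Step 1
Reactants: 1 3-methylbut-2-enal
Product: 2 (E)-tert-butyldimethyl[(3-methylbuta-1,3-dien-1-yl)oxy]silane
Conditions: TBSOTf, Et3N, Et2O, 0 °C → rt
Reagents that add atoms: tert-butyldimethylsilyl triflate, CC(C)(C)[Si](C)(C)OS(=O)(=O)C(F)(F)F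
Why: Silylation of the enal oxygen gives a silyloxyallyl cation that loses a γ-proton to Et3N (vinylogous silyl enol ether formation); the s-trans enal should give the (E)-dienol ether.

Step 2
Reactants: 2 (E)-tert-butyldimethyl[(3-methylbuta-1,3-dien-1-yl)oxy]silane; 3 thymoquinone (2-isopropyl-5-methyl-1,4-benzoquinone)
Product: 4 10α-(tert-butyldimethylsilyloxy)-4-isopropyl-1β,8-dimethyl-6βH-bicyclo[4.4.0]deca-3,8-diene-2,5-dione (cis-fused)
Conditions: (S)-BINOL (10 mol %), TiCl2(OiPr)2 (10 mol %), toluene, −30 °C
Reagents that add atoms: none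
Why: Endo Diels–Alder reaction at the less hindered, methyl-substituted double bond of the quinone; the diene terminus C7, made nucleophilic by the 1-silyloxy and 3-methyl groups, bonds to the unsubstituted carbon C6 so that C10 joins the methyl-bearing C1. Endo addition gives the cis fusion with the silyloxy group trans to the angular methyl group, and the chiral titanium Lewis acid selects the quinone face and so the configuration of C1.

Step 3
Reactants: 4 10α-(tert-butyldimethylsilyloxy)-4-isopropyl-1β,8-dimethyl-6βH-bicyclo[4.4.0]deca-3,8-diene-2,5-dione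
Product: 5 10α-(tert-butyldimethylsilyloxy)-3β,4β-epoxy-4α-isopropyl-1β,8-dimethyl-6βH-bicyclo[4.4.0]dec-8-ene-2,5-dione
Conditions: tBuOOH (decane), DBU, CH2Cl2, 0 °C
Reagents that add atoms: tert-butyl hydroperoxide, CC(C)(C)OO
Why: Weitz–Scheffer epoxidation: the peroxide anion adds to the ene-dione from the convex β face of the cis-fused bicycle (the α face is covered by ring B) and closes to the 3β,4β-epoxide, which fixes the C4–O configuration.

Step 4
Reactants: 5 10α-(tert-butyldimethylsilyloxy)-3β,4β-epoxy-4α-isopropyl-1β,8-dimethyl-6βH-bicyclo[4.4.0]dec-8-ene-2,5-dione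
Product: 6 10α-(tert-butyldimethylsilyloxy)-3β,4β-epoxy-4α-isopropyl-1β,8-dimethyl-2-oxobicyclo[4.4.0]deca-5,8-dien-5-yl trifluoromethanesulfonate
Conditions: KHMDS, THF, −78 °C; then PhNTf2, −78 → 0 °C
Reagents that add atoms: N-phenylbis(trifluoromethanesulfonimide), O=S(=O)(N(c1ccccc1)S(=O)(=O)C(F)(F)F)C(F)(F)F
Why: C6–H is the only enolisable position (C1 and C4 are quaternary); the potassium enolate is trapped on oxygen as the enol triflate, which marks the C5 oxygen for removal and deletes the C6 stereocentre.

Step 5
Reactants: 6 10α-(tert-butyldimethylsilyloxy)-3β,4β-epoxy-4α-isopropyl-1β,8-dimethyl-2-oxobicyclo[4.4.0]deca-5,8-dien-5-yl trifluoromethanesulfonate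
Product: 7 10α-(tert-butyldimethylsilyloxy)-4β-hydroxy-4α-isopropyl-1β,8-dimethyl-2-oxobicyclo[4.4.0]deca-5,8-dien-5-yl trifluoromethanesulfonate
Conditions: SmI2 (2.2 equiv), THF/MeOH, −90 °C
Reagents that add atoms: none
Why: Reduction of an α,β-epoxy ketone by divalent samarium: the ketyl of the C2 ketone (the only carbonyl left) cleaves the adjacent C3–O bond, and protonation gives the β-hydroxy ketone with the tertiary C4–OH kept on the β face.

Step 6
Reactants: 7 10α-(tert-butyldimethylsilyloxy)-4β-hydroxy-4α-isopropyl-1β,8-dimethyl-2-oxobicyclo[4.4.0]deca-5,8-dien-5-yl trifluoromethanesulfonate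
Product: 8 10α-(tert-butyldimethylsilyloxy)-2α,4β-dihydroxy-4α-isopropyl-1β,8-dimethylbicyclo[4.4.0]deca-5,8-dien-5-yl trifluoromethanesulfonate
Conditions: Me4NBH(OAc)3, MeCN/AcOH (1:1), −30 °C
Reagents that add atoms: none
Why: Evans–Saksena reduction: the pseudoaxial C4 hydroxyl binds the acetoxyborohydride and delivers hydride to the β face of the C2 carbonyl, which should give the 1,3-anti diol (2α-OH).

Step 7
Reactants: 8 10α-(tert-butyldimethylsilyloxy)-2α,4β-dihydroxy-4α-isopropyl-1β,8-dimethylbicyclo[4.4.0]deca-5,8-dien-5-yl trifluoromethanesulfonate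
Product: 9 10α-(tert-butyldimethylsilyloxy)-4α-isopropyl-1β,8-dimethylbicyclo[4.4.0]deca-5,8-diene-2α,4β-diol
Conditions: Pd(OAc)2 (5 mol %), PPh3, HCO2H, Bu3N, DMF, 60 °C
Reagents that add atoms: none
Why: Palladium-catalysed formate reduction of an enol triflate: oxidative addition of zerovalent palladium, formate exchange, loss of CO2 and reductive elimination replace OTf by H and leave the C5=C6 alkene next to the tertiary allylic alcohol.

Step 8
Reactants: 9 10α-(tert-butyldimethylsilyloxy)-4α-isopropyl-1β,8-dimethylbicyclo[4.4.0]deca-5,8-diene-2α,4β-diol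
Product: 10 10α-(tert-butyldimethylsilyloxy)-4β-hydroxy-4α-isopropyl-1β,8-dimethylbicyclo[4.4.0]deca-5,8-dien-2α-yl acetate
Conditions: Ac2O, pyridine, DMAP (cat.), CH2Cl2, rt
Reagents that add atoms: acetic anhydride, CC(=O)OC(C)=O
Why: DMAP-catalysed acetylation of the secondary C2 alcohol; the hindered tertiary C4 alcohol should not be acylated under these conditions.

Step 9
Reactants: 10 10α-(tert-butyldimethylsilyloxy)-4β-hydroxy-4α-isopropyl-1β,8-dimethylbicyclo[4.4.0]deca-5,8-dien-2α-yl acetate
Product: 11 4β,10α-dihydroxy-4α-isopropyl-1β,8-dimethylbicyclo[4.4.0]deca-5,8-dien-2α-yl acetate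
Conditions: TBAF, AcOH, THF, rt
Reagents that add atoms: none
Why: Fluoride cleaves the Si–O bond; buffering with acetic acid should keep the C10 alkoxide from inducing acetyl migration from C2.

Step 10
Reactants: 11 4β,10α-dihydroxy-4α-isopropyl-1β,8-dimethylbicyclo[4.4.0]deca-5,8-dien-2α-yl acetate
Product: 12 4β-hydroxy-4α-isopropyl-1β,8-dimethyl-10-oxobicyclo[4.4.0]deca-5,8-dien-2α-yl acetate
Conditions: DMP, pyridine, CH2Cl2, 0 °C → rt
Reagents that add atoms: none
Why: Dess–Martin oxidation of the secondary allylic alcohol to the enone removes the C10 configuration left by the endo cycloaddition; the tertiary alcohol is inert, and 12 is taken on at once to avoid base-induced migration of the C5=C6 bond into conjugation.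

Step 11
Reactants: 12 4β-hydroxy-4α-isopropyl-1β,8-dimethyl-10-oxobicyclo[4.4.0]deca-5,8-dien-2α-yl acetate
Product: 13 4β,10β-dihydroxy-4α-isopropyl-1β,8-dimethylbicyclo[4.4.0]deca-5,8-dien-2α-yl acetate
Conditions: NaBH4, CeCl3·7H2O, MeOH, −78 °C
Reagents that add atoms: none
Why: Luche reduction (1,2-selective): hydride should attack the C10 carbonyl anti to the axial angular methyl group on C1, as is usual for ketones next to the angular methyl group of 1-methyloctalins, giving the 10β alcohol cis to CH3.

Step 12
Reactants: 13 4β,10β-dihydroxy-4α-isopropyl-1β,8-dimethylbicyclo[4.4.0]deca-5,8-dien-2α-yl acetate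
Product: 14 2α-acetoxy-4β-hydroxy-4α-isopropyl-1β,8-dimethylbicyclo[4.4.0]deca-5,8-dien-10β-yl benzoate
Conditions: BzCl, pyridine, DMAP, CH2Cl2, 40 °C
Reagents that add atoms: benzoyl chloride, O=C(Cl)c1ccccc1
Why: DMAP-catalysed benzoylation of the secondary allylic alcohol; the tertiary C4–OH stays free and is needed as the directing group of the next step.

Step 13
Reactants: 14 2α-acetoxy-4β-hydroxy-4α-isopropyl-1β,8-dimethylbicyclo[4.4.0]deca-5,8-dien-10β-yl benzoate
Product: 16 2α-acetoxy-4β,5β,6β-trihydroxy-4α-isopropyl-1β,8-dimethylbicyclo[4.4.0]dec-8-en-10β-yl benzoate, via osmate ester 15 (not isolated)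
Conditions: OsO4 (1.05 equiv), TMEDA (1.1 equiv), CH2Cl2, −78 °C; then aq. Na2SO3, THF, 40 °C
Reagents that add atoms: osmium tetroxide, O=[Os](=O)(=O)=O
Why: Hydroxyl-directed dihydroxylation: the OsO4·TMEDA complex is hydrogen-bonded by the pseudoaxial C4–OH and adds suprafacially to the β face of the adjacent C5=C6 bond, which should give the all-cis 4β,5β,6β-triol after reductive cleavage of the hexavalent osmium ester 15. The same hydrogen bond selects this alkene over C8=C9.

Step 14
Reactants: 16 2α-acetoxy-4β,5β,6β-trihydroxy-4α-isopropyl-1β,8-dimethylbicyclo[4.4.0]dec-8-en-10β-yl benzoate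
Product: 17 2α-acetoxy-4β,6β-dihydroxy-4α-isopropyl-5β-(methanesulfonyloxy)-1β,8-dimethylbicyclo[4.4.0]dec-8-en-10β-yl benzoate
Conditions: MsCl, Et3N, CH2Cl2, −20 °C
Reagents that add atoms: methanesulfonyl chloride, CS(=O)(=O)Cl
Why: Only the secondary C5 hydroxyl is sulfonylated (sulfene mechanism); the two flanking tertiary alcohols should not react at low temperature.

Step 15
Reactants: 17 2α-acetoxy-4β,6β-dihydroxy-4α-isopropyl-5β-(methanesulfonyloxy)-1β,8-dimethylbicyclo[4.4.0]dec-8-en-10β-yl benzoate
Product: 19 2α-acetoxy-10β-benzoyloxy-4β-hydroxy-5αH-dauc-8-en-6-one, via aluminium alkoxide 18 (not isolated)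
Conditions: Et3Al (4 equiv), CH2Cl2, −78 → 0 °C; aq. Rochelle salt work-up
Reagents that add atoms: none
Why: Et3Al turns both tertiary hydroxyls into aluminium alkoxides (18) and activates the mesylate; the C6–O lone pair pushes while the anti-periplanar C6–C1 σ bond migrates to C5 with loss of mesylate, a concerted pinacol-type (semipinacol) 1,2-alkyl shift whose closest known forms are the organoaluminium-promoted rearrangement of β-mesyloxy alcohols and the rearrangement of decalin-diol monosulfonates to hydroazulenones. The cyclopentane (C1–C5) is closed by the new C1–C5 bond through backside, 3-exo-tet-like displacement at C5, and the cycloheptenone (C1, C5–C10) arises from the same bond switch as a one-carbon enlargement of ring B, C6 becoming the ketone. C5 is the only stereocentre created: it is inverted, so the β-mesylate fixed in steps 13 and 14 gives the 5α-hydrogen, while C1 migrates with retention, which makes the ring fusion trans. The step needs migration of C1 and not of C3 or C7: in the preferred chair of ring A (isopropyl, acetate, C1 methyl and mesylate all equatorial) the equatorial C5–O bond is anti-periplanar only to the ring bonds C6–C1 and C4–C3, C7 is gauche, and the quaternary, electron-rich C1 should migrate far more readily than the primary C3. The aluminium aldolate should hold the β-hydroxy ketone against retro-aldol cleavage until the cold work-up.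

Step 16
Reactants: 19 2α-acetoxy-10β-benzoyloxy-4β-hydroxy-5αH-dauc-8-en-6-one
Product: 20 2α-acetoxy-10β-benzoyloxy-5αH-dauc-8-ene-4β,6α-diol
Conditions: Me4NBH(OAc)3, MeCN/AcOH (1:1), −30 °C
Reagents that add atoms: none
Why: Evans–Saksena reduction: hydride is delivered from the boron bound to the C4–OH, which lies on the β side of the seven-membered ring, to the β face of the C6 ketone; this should give the 1,3-anti diol, that is the 6α-alcohol, under acidic conditions that avoid retro-aldol cleavage.

Step 17
Reactants: 20 2α-acetoxy-10β-benzoyloxy-5αH-dauc-8-ene-4β,6α-diol; 21 angelic acid [(Z)-2-methylbut-2-enoic acid]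
Product: 23 target: 2α-acetoxy-6α-angeloyloxy-10β-benzoyloxy-4β-hydroxy-5αH-dauc-8-ene, via mixed anhydride 22 (not isolated)
Conditions: 21, 2,4,6-trichlorobenzoyl chloride, Et3N, toluene, rt; then 20, toluene, 80 °C
Reagents that add atoms: none
Why: Yamaguchi esterification: the mixed anhydride 22 acylates the secondary C6–OH at its less hindered angeloyl carbonyl; leaving out DMAP and strong base should keep the (Z)-alkene from isomerising, and the tertiary C4–OH stays free.

## Compound list

1 | 3-methylbut-2-enal | CC(C)=CC=O | starting material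
2 | (E)-tert-butyldimethyl[(3-methylbuta-1,3-dien-1-yl)oxy]silane | C=C(C)/C=C/O[Si](C)(C)C(C)(C)C | intermediate
3 | thymoquinone (2-isopropyl-5-methyl-1,4-benzoquinone) | CC1=CC(=O)C(C(C)C)=CC1=O | starting material
4 | 10α-(tert-butyldimethylsilyloxy)-4-isopropyl-1β,8-dimethyl-6βH-bicyclo[4.4.0]deca-3,8-diene-2,5-dione (cis-fused endo adduct) | CC(C)(C)[Si](C)(C)O[C@@H]1C=C(C)C[C@@H]2C(=O)C(C(C)C)=CC(=O)[C@]12C | intermediate
5 | 10α-(tert-butyldimethylsilyloxy)-3β,4β-epoxy-4α-isopropyl-1β,8-dimethyl-6βH-bicyclo[4.4.0]dec-8-ene-2,5-dione | CC(C)(C)[Si](C)(C)O[C@@H]1C=C(C)C[C@@H]2C(=O)[C@@]3(C(C)C)O[C@H]3C(=O)[C@]12C | intermediate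
6 | 10α-(tert-butyldimethylsilyloxy)-3β,4β-epoxy-4α-isopropyl-1β,8-dimethyl-2-oxobicyclo[4.4.0]deca-5,8-dien-5-yl trifluoromethanesulfonate | CC(C)(C)[Si](C)(C)O[C@@H]1C=C(C)CC2=C(OS(=O)(=O)C(F)(F)F)[C@@]3(C(C)C)O[C@H]3C(=O)[C@]12C | intermediate
7 | 10α-(tert-butyldimethylsilyloxy)-4β-hydroxy-4α-isopropyl-1β,8-dimethyl-2-oxobicyclo[4.4.0]deca-5,8-dien-5-yl trifluoromethanesulfonate | CC(C)(C)[Si](C)(C)O[C@@H]1C=C(C)CC2=C(OS(=O)(=O)C(F)(F)F)[C@](O)(C(C)C)CC(=O)[C@]12C | intermediate
8 | 10α-(tert-butyldimethylsilyloxy)-2α,4β-dihydroxy-4α-isopropyl-1β,8-dimethylbicyclo[4.4.0]deca-5,8-dien-5-yl trifluoromethanesulfonate | CC(C)(C)[Si](C)(C)O[C@@H]1C=C(C)CC2=C(OS(=O)(=O)C(F)(F)F)[C@](O)(C(C)C)C[C@H](O)[C@]12C | intermediate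
9 | 10α-(tert-butyldimethylsilyloxy)-4α-isopropyl-1β,8-dimethylbicyclo[4.4.0]deca-5,8-diene-2α,4β-diol | CC(C)(C)[Si](C)(C)O[C@@H]1C=C(C)CC2=C[C@](O)(C(C)C)C[C@H](O)[C@]12C | intermediate
10 | 10α-(tert-butyldimethylsilyloxy)-4β-hydroxy-4α-isopropyl-1β,8-dimethylbicyclo[4.4.0]deca-5,8-dien-2α-yl acetate | CC(C)(C)[Si](C)(C)O[C@@H]1C=C(C)CC2=C[C@](O)(C(C)C)C[C@H](OC(C)=O)[C@]12C | intermediate
11 | 4β,10α-dihydroxy-4α-isopropyl-1β,8-dimethylbicyclo[4.4.0]deca-5,8-dien-2α-yl acetate | O[C@@H]1C=C(C)CC2=C[C@](O)(C(C)C)C[C@H](OC(C)=O)[C@]12C | intermediate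
12 | 4β-hydroxy-4α-isopropyl-1β,8-dimethyl-10-oxobicyclo[4.4.0]deca-5,8-dien-2α-yl acetate | O=C1C=C(C)CC2=C[C@](O)(C(C)C)C[C@H](OC(C)=O)[C@]12C | intermediate
13 | 4β,10β-dihydroxy-4α-isopropyl-1β,8-dimethylbicyclo[4.4.0]deca-5,8-dien-2α-yl acetate | O[C@H]1C=C(C)CC2=C[C@](O)(C(C)C)C[C@H](OC(C)=O)[C@]12C | intermediate
14 | 2α-acetoxy-4β-hydroxy-4α-isopropyl-1β,8-dimethylbicyclo[4.4.0]deca-5,8-dien-10β-yl benzoate | O=C(O[C@H]1C=C(C)CC2=C[C@](O)(C(C)C)C[C@H](OC(C)=O)[C@]12C)c1ccccc1 | intermediate
15 | cyclic 5β,6β-osmate ester of 14 with chelating TMEDA | O=C(O[C@H]1C=C(C)C[C@@]23O[Os-2]4(=O)(=O)(O[C@H]3[C@](O)(C(C)C)C[C@H](OC(C)=O)[C@]12C)[N+](C)(C)CC[N+]4(C)C)c1ccccc1 | intermediate (not isolated)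
16 | 2α-acetoxy-4β,5β,6β-trihydroxy-4α-isopropyl-1β,8-dimethylbicyclo[4.4.0]dec-8-en-10β-yl benzoate (cis-fused) | O=C(O[C@H]1C=C(C)C[C@]2(O)[C@@H](O)[C@](O)(C(C)C)C[C@H](OC(C)=O)[C@]12C)c1ccccc1 | intermediate
17 | 2α-acetoxy-4β,6β-dihydroxy-4α-isopropyl-5β-(methanesulfonyloxy)-1β,8-dimethylbicyclo[4.4.0]dec-8-en-10β-yl benzoate (cis-fused) | O=C(O[C@H]1C=C(C)C[C@]2(O)[C@@H](OS(C)(=O)=O)[C@](O)(C(C)C)C[C@H](OC(C)=O)[C@]12C)c1ccccc1 | intermediate
18 | 4,6-bis(diethylaluminium) alkoxide of 17 | O=C(O[C@H]1C=C(C)C[C@]2(O[Al](CC)CC)[C@@H](OS(C)(=O)=O)[C@](O[Al](CC)CC)(C(C)C)C[C@H](OC(C)=O)[C@]12C)c1ccccc1 | intermediate (not isolated)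
19 | 2α-acetoxy-10β-benzoyloxy-4β-hydroxy-5αH-dauc-8-en-6-one (trans-fused) | O=C1CC(C)=C[C@H](OC(=O)c2ccccc2)[C@@]2(C)[C@@H](OC(C)=O)C[C@@](O)(C(C)C)[C@H]12 | intermediate
20 | 2α-acetoxy-10β-benzoyloxy-5αH-dauc-8-ene-4β,6α-diol | O[C@H]1CC(C)=C[C@H](OC(=O)c2ccccc2)[C@@]2(C)[C@@H](OC(C)=O)C[C@@](O)(C(C)C)[C@H]12 | intermediate
21 | angelic acid [(Z)-2-methylbut-2-enoic acid] | C/C=C(/C)C(=O)O | starting material
22 | angelic 2,4,6-trichlorobenzoic anhydride | C/C=C(/C)C(=O)OC(=O)c1c(Cl)cc(Cl)cc1Cl | intermediate (not isolated)
23 | (1R,2S,4R,5S,6S,10S)-2-acetoxy-10-benzoyloxy-4-hydroxydauc-8-en-6-yl (Z)-2-methylbut-2-enoate | C/C=C(/C)C(=O)O[C@H]1CC(C)=C[C@H](OC(=O)c2ccccc2)[C@@]2(C)[C@@H](OC(C)=O)C[C@@](O)(C(C)C)[C@H]12 | target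

## Step count and least certain steps

Total: 17 steps. Longest linear sequence: 17 steps (1 → 23); 3 and 21 enter as purchased.

Step 15 (key step). The C4–C3 bond is also anti-periplanar to the mesylate, so a shift of C3 driven by the C4 alkoxide (contraction of ring A to an acylcyclopentane) may compete. The aluminium aldolate may also undergo retro-aldol cleavage, and the Lewis acid may ionise the allylic benzoate. Fallback: the leaving group is tied to the C4 oxygen, so that this oxygen can neither push nor form an aldolate. Triol 16 is treated with SOCl2 and Et3N to give the cyclic 4β,5β-sulfite F1, which is oxidised with RuCl3 (cat.) and NaIO4 to the cyclic sulfate F2 (the C5/C6 regioisomer, if it forms, is hydrolysed back to 16). NaH in THF then lets the C6 alkoxide drive the same C1 shift with opening of the sulfate to the C4 sulfate monoester F3, and H2SO4 (cat.) in wet THF hydrolyses F3 to 19, where the route is rejoined.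

Step 2. The Lewis acid can bind either quinone carbonyl, so enantiofacial discrimination may be poor and site or regioselectivity may erode; the silyl dienol ether may also be cleaved. Fallback: 2 and 3 are combined without catalyst (toluene, 60 °C), where only the intrinsic polarisation of the diene and the smaller methyl group steer the reaction. This gives 4 together with its mirror-image adduct F4, and the two are separated by preparative chromatography on a chiral stationary phase; the route is rejoined at 4.

Step 13. Osmylation of the more electron-rich C8=C9 bond may compete, and hindrance by the C1 methyl group may slow the directed addition or lower its facial selectivity.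

Step 11. Hydride delivery syn to the angular methyl group (poor facial selectivity) would return the 10α epimer 11. Fallback: the redox inversion is replaced by a substitution: a Mitsunobu reaction of 11 with benzoic acid (PPh3, DIAD, toluene) inverts C10 and installs the benzoate in one operation, rejoining the route at 14 without 12 and 13.

Step 17. The angeloyl unit may isomerise to the tigloyl unit during activation, and the acylation of the hindered C6–OH may stall. Fallback: the (Z)-enoate is built on the molecule. Alcohol 20 is acylated with 2-[bis(2,2,2-trifluoroethoxy)phosphoryl]propanoic acid (DCC, DMAP) to the phosphonopropionate F5 (mixture at the phosphonate α-carbon), and a Still–Gennari olefination with acetaldehyde (KHMDS, 18-crown-6, THF, −78 °C) gives the Z-trisubstituted ester 23.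

## Further compounds

F1 | step 15 | cyclic 4β,5β-sulfite of 16 (mixture at sulfur) | O=C(O[C@H]1C=C(C)C[C@]2(O)[C@H]3OS(=O)O[C@@]3(C(C)C)C[C@H](OC(C)=O)[C@]12C)c1ccccc1
F2 | step 15 | cyclic 4β,5β-sulfate of 16 | O=C(O[C@H]1C=C(C)C[C@]2(O)[C@H]3OS(=O)(=O)O[C@@]3(C(C)C)C[C@H](OC(C)=O)[C@]12C)c1ccccc1
F3 | step 15 | 4-O-sulfate monoester of 19 | O=C1CC(C)=C[C@H](OC(=O)c2ccccc2)[C@@]2(C)[C@@H](OC(C)=O)C[C@@](OS(=O)(=O)O)(C(C)C)[C@H]12
F4 | step 2 | mirror image of 4 | CC(C)(C)[Si](C)(C)O[C@H]1C=C(C)C[C@H]2C(=O)C(C(C)C)=CC(=O)[C@@]12C
F5 | step 17 | 6-O-{2-[bis(2,2,2-trifluoroethoxy)phosphoryl]propanoyl} derivative of 20 | CC(C(=O)O[C@H]1CC(C)=C[C@H](OC(=O)c2ccccc2)[C@@]2(C)[C@@H](OC(C)=O)C[C@@](O)(C(C)C)[C@H]12)P(=O)(OCC(F)(F)F)OCC(F)(F)F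
F0 | step 11 | none | none
A1 | alternative 1 | metathesis precursor: cyclopentane with the C10 vinyl carbinol benzoate on C1 and the C6 methallyl carbinol angelate on C5 | C=C[C@H](OC(=O)c1ccccc1)[C@@]2(C)[C@@H](OC(C)=O)C[C@@](O)(C(C)C)[C@@H]2[C@@H](OC(=O)/C(C)=C\C)CC(C)=C
A2 | alternative 2 | enol acetate of the cis-bicyclo[3.3.0]octane-2,4-dione carrying C1-CH3, C2-OAc and C4(OH)-isopropyl | CC(=O)OC1=CC(=O)[C@@]2(C)[C@@H](OC(C)=O)C[C@@](O)(C(C)C)[C@@H]12
A3 | alternative 2 | cis-fused 2α-acetoxy-4β-hydroxy-8-methylene-daucane-6,10-dione | C=C1CC(=O)[C@@H]2[C@](O)(C(C)C)C[C@H](OC(C)=O)[C@]2(C)C(=O)C1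
A4 | alternative 3 | cycloheptenone with the quaternary C1 carrying the CH(OAc)CH2C(=O)iPr chain and the C10 benzoate | CC(C)C(=O)C[C@H](OC(C)=O)[C@@]1(C)CC(=O)CC(C)=C[C@@H]1OC(=O)c1ccccc1
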